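The route rests on the disconnection between C5 of the imidazole ring and the benzylic CH2 of the 3-hydroxy-4,5-dimethoxybenzyl group. C5 is the only ring CH of 4-(4-methoxybenzyl)-1-methyl-1H-imidazol-2-amine and the nucleophilic terminus of the vinylogous guanidine H2N–C2=N3–C4=C5, flanked by N1–CH3. In one operation it is joined, without protecting groups, to 3-hydroxy-4,5-dimethoxybenzaldehyde by hydroxyalkylation and ionic hydrogenation of the resulting carbinol, which completes the carbon skeleton. The aminoimidazole comes from alkyne hydroamination of a propargylguanidine; the 4-amino-1-methylimidazole-2,5-dione ring is attached last by condensation with 1-methylparabanic acid.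

Key step: step 4

Remark: the target has no stereocentre; the amino tautomer of the 4-amino-1-methylimidazole-2,5-dione unit (ring C=N, exocyclic NH) is taken as the product form.

Step 1
Reactants: 1 4-iodoanisole; 2 N-methylprop-2-yn-1-amine
Product: 3 3-(4-methoxyphenyl)-N-methylprop-2-yn-1-amine
Conditions: PdCl2(PPh3)2 (2 mol %), CuI (4 mol %), Et3N, THF, rt, Ar
Reagents that add atoms: none
Why: Sonogashira coupling of an aryl iodide with a terminal alkyne should give the aryl alkyne, the secondary propargylic amine being a spectator under amine-base conditions.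

Step 2
Reactants: 3 3-(4-methoxyphenyl)-N-methylprop-2-yn-1-amine; 4 N,N'-bis(tert-butoxycarbonyl)-1H-pyrazole-1-carboxamidine
Product: 5 N,N'-bis(tert-butoxycarbonyl)-N''-[3-(4-methoxyphenyl)prop-2-yn-1-yl]-N''-methylguanidine
Conditions: MeCN, rt to 40 °C
Reagents that add atoms: none
Why: Guanylation of an amine by addition–elimination at the amidine carbon of the reagent, with pyrazole as the leaving group, is reliable for secondary amines.

Step 3
Reactants: 5 N,N'-bis(tert-butoxycarbonyl)-N''-[3-(4-methoxyphenyl)prop-2-yn-1-yl]-N''-methylguanidine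
Product: 7 4-(4-methoxybenzyl)-1-methyl-1H-imidazol-2-amine, via Z-benzylidene ene-guanidine 6 (not isolated)
Conditions: AgNO3 (10 mol %), MeCN, rt; concentrate; then TFA–CH2Cl2 (1:1), rt; aq. K2CO3 work-up, Ar
Reagents that add atoms: none
Why: Silver(I)-catalysed 5-exo-dig intramolecular hydroamination of the alkyne by the carbamate N–H (anti addition, hence Z) is followed by acidolytic Boc cleavage, during which the exocyclic C=C moves into the ring by a proton shift to give the aromatic 2-aminoimidazole.

Step 4
Reactants: 7 4-(4-methoxybenzyl)-1-methyl-1H-imidazol-2-amine; 8 3-hydroxy-4,5-dimethoxybenzaldehyde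
Product: 10 5-{[2-amino-4-(4-methoxybenzyl)-1-methyl-1H-imidazol-5-yl]methyl}-2,3-dimethoxyphenol, via imidazol-5-yl aryl carbinol 9 (not isolated)
Conditions: 8 (1.5 equiv), MeOH, 50 °C, Ar; evaporate; TFA–CH2Cl2 (1:1), 0 °C, 15 min; then Et3SiH (5 equiv), 0 °C to rt; aq. NaHCO3
Reagents that add atoms: none
Why: The free base 7 attacks the aldehyde carbon of 8 through C5, the carbon terminus of the H2N–C2=N3–C4=C5 vinylogous guanidine, and loss of the C5 proton restores the aromatic ring to give carbinol 9; in TFA the hydroxyl leaves to form a benzylic/2-amino-diazafulvenium cation stabilised by both rings, which Et3SiH reduces to the CH2 bridge. The closest known reaction types are the C-hydroxyalkylation of 2-aminoimidazoles by aldehydes under neutral conditions and the ionic hydrogenation (Et3SiH/TFA) of imidazolyl aryl carbinols, together a reductive Friedel–Crafts benzylation. No ring is closed, and the carbinol carbon of 9 is formed as a racemate and ends as a CH2 group, so no stereocentre remains. The step needs C- over N-selectivity and mono-alkylation: C4 and N1 are blocked so C5 is the only carbon site, condensation at nitrogen is reversible and should revert in the acid before the silane is added, and in TFA unreacted 7 is protonated and should not intercept the cation to give a bis(imidazolyl)methane. The free phenol needs no protection because neither stage uses a base or an electrophile for oxygen.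

Step 5
Reactants: 11 N-methylurea; 12 oxalyl chloride
Product: 13 1-methylimidazolidine-2,4,5-trione (1-methylparabanic acid)
Conditions: THF, 0 °C to reflux
Reagents that add atoms: none
Why: Cyclocondensation by double N-acylation of the urea with the bis(acid chloride) should close the five-membered trione ring with loss of two HCl.

Step 6
Reactants: 10 5-{[2-amino-4-(4-methoxybenzyl)-1-methyl-1H-imidazol-5-yl]methyl}-2,3-dimethoxyphenol; 13 1-methylimidazolidine-2,4,5-trione
Product: 15 4-{[5-(3-hydroxy-4,5-dimethoxybenzyl)-4-(4-methoxybenzyl)-1-methyl-1H-imidazol-2-yl]amino}-1-methyl-1H-imidazole-2,5-dione, via O-trimethylsilyl imidate 14 (not isolated)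
Conditions: 13 (2 equiv), N,O-bis(trimethylsilyl)acetamide (2 equiv), MeCN, rt to 60 °C; evaporate; then 10, toluene, reflux; MeOH then aq. NaHCO3 work-up
Reagents that add atoms: none
Why: Silylation turns the N3–H/C4=O lactam of 13 into the O-silyl imidate 14, and addition–elimination at its C4 by the 2-amino group of 10 (amidine-forming condensation, loss of trimethylsilanol) should give the amidine regioselectively, as established for phenolic 2-aminoimidazoles with silylated 1-methylparabanic acid.

Compound list
1 | 4-iodoanisole | COc1ccc(I)cc1 | starting material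
2 | N-methylprop-2-yn-1-amine | CNCC#C | starting material
3 | 3-(4-methoxyphenyl)-N-methylprop-2-yn-1-amine | CNCC#Cc1ccc(OC)cc1 | intermediate
4 | N,N'-bis(tert-butoxycarbonyl)-1H-pyrazole-1-carboxamidine | CC(C)(C)OC(=O)NC(=NC(=O)OC(C)(C)C)n1cccn1 | starting material
5 | N,N'-bis(tert-butoxycarbonyl)-N''-[3-(4-methoxyphenyl)prop-2-yn-1-yl]-N''-methylguanidine | COc1ccc(C#CCN(C)C(=NC(=O)OC(C)(C)C)NC(=O)OC(C)(C)C)cc1 | intermediate
6 | tert-butyl (5Z)-2-[(tert-butoxycarbonyl)imino]-5-(4-methoxybenzylidene)-3-methylimidazolidine-1-carboxylate | COc1ccc(/C=C2/CN(C)C(=NC(=O)OC(C)(C)C)N2C(=O)OC(C)(C)C)cc1 | intermediate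
7 | 4-(4-methoxybenzyl)-1-methyl-1H-imidazol-2-amine | COc1ccc(Cc2cn(C)c(N)n2)cc1 | intermediate
8 | 3-hydroxy-4,5-dimethoxybenzaldehyde | COc1cc(C=O)cc(O)c1OC | starting material
9 | [2-amino-4-(4-methoxybenzyl)-1-methyl-1H-imidazol-5-yl](3-hydroxy-4,5-dimethoxyphenyl)methanol (racemic) | COc1ccc(Cc2nc(N)n(C)c2C(O)c2cc(O)c(OC)c(OC)c2)cc1 | intermediate
10 | 5-{[2-amino-4-(4-methoxybenzyl)-1-methyl-1H-imidazol-5-yl]methyl}-2,3-dimethoxyphenol | COc1ccc(Cc2nc(N)n(C)c2Cc2cc(O)c(OC)c(OC)c2)cc1 | intermediate
11 | N-methylurea | CNC(N)=O | starting material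
12 | oxalyl chloride | O=C(Cl)C(=O)Cl | starting material
13 | 1-methylimidazolidine-2,4,5-trione | CN1C(=O)NC(=O)C1=O | intermediate
14 | 1-methyl-4-(trimethylsilyloxy)-1H-imidazole-2,5-dione | CN1C(=O)N=C(O[Si](C)(C)C)C1=O | intermediate
15 | 4-{[5-(3-hydroxy-4,5-dimethoxybenzyl)-4-(4-methoxybenzyl)-1-methyl-1H-imidazol-2-yl]amino}-1-methyl-1H-imidazole-2,5-dione | COc1ccc(Cc2nc(NC3=NC(=O)N(C)C3=O)n(C)c2Cc2cc(O)c(OC)c(OC)c2)cc1 | target

Total step count: 6. Longest linear sequence: 5 steps (1, 2, 3, 4, 6); step 5 is a one-step side branch.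

Steps most likely to fail

Step 4. The hydroxyalkylation may stop at an unfavourable equilibrium with this electron-rich aryl aldehyde, or condensation at nitrogen may survive into the reduction and lead to N-benzylation. The fallback sets out from 7 and comes back at 10, and replaces the innate nucleophilicity of C5 by a site-specific organomagnesium. The amino group of 7 is masked with DMF dimethyl acetal (toluene, 80 °C) as N'-[4-(4-methoxybenzyl)-1-methyl-1H-imidazol-2-yl]-N,N-dimethylformimidamide F1. NIS (MeCN, 0 °C) should iodinate the only free ring position to give N'-[5-iodo-4-(4-methoxybenzyl)-1-methyl-1H-imidazol-2-yl]-N,N-dimethylformimidamide F2. Iodine–magnesium exchange with i-PrMgCl·LiCl (THF, −20 °C) gives the imidazol-5-ylmagnesium chloride F3. This is added to sodium 5-formyl-2,3-dimethoxyphenolate F4, made from 8 with NaH in THF, to give after NH4Cl quench the formamidine-protected carbinol F5. Et3SiH/TFA in CH2Cl2 reduces it to the formamidine-protected 5-benzylimidazole F6, and hydrazine hydrate in EtOH at reflux removes the formamidine to return to 10.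

Step 6. The amine may attack a wrong carbonyl of the trione, or the condensation may stall while the electron-rich aminoimidazole degrades at reflux. The fallback sets out from 10 and comes back at 15, and builds the ring on the nitrogen so that the N-methyl position is fixed by construction. Compound 10 is treated with ethyl 2-ethoxy-2-iminoacetate (EtOH, rt) to give ethyl 2-{[5-(3-hydroxy-4,5-dimethoxybenzyl)-4-(4-methoxybenzyl)-1-methyl-1H-imidazol-2-yl]amino}-2-iminoacetate F7. Methyl isocyanate (1.1 equiv, Et3N, THF, 0 °C) carbamoylates the amidine NH, which should react faster than the uncatalysed phenol, to give ethyl 2-{[5-(3-hydroxy-4,5-dimethoxybenzyl)-4-(4-methoxybenzyl)-1-methyl-1H-imidazol-2-yl]amino}-2-[(methylcarbamoyl)imino]acetate F8. On warming, 5-exo-trig attack of the NHMe nitrogen on the ester with loss of ethanol should give 15.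

Step 3. The hydroamination may be slow or give some 6-endo closure, and the acid stage may leave the exocyclic alkene unisomerised. The fallback sets out from 3 and comes back at 7, and makes the ring by condensation instead of hydroamination. Boc2O (CH2Cl2, rt) gives tert-butyl [3-(4-methoxyphenyl)prop-2-yn-1-yl](methyl)carbamate F9. Ph3PAuNTf2 (cat., CH2Cl2, rt) should cyclise the carbamate oxygen onto the alkyne with loss of isobutene to give (5Z)-5-(4-methoxybenzylidene)-3-methyl-1,3-oxazolidin-2-one F10. Aqueous HCl at reflux hydrolyses and decarboxylates it to 1-(4-methoxyphenyl)-3-(methylamino)propan-2-one hydrochloride F11. Marckwald-type condensation with cyanamide (water, pH 4.5, 95 °C; NaOH work-up) gives 7, the methylamino nitrogen becoming N1 and the ketone carbon C4.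

Further compounds
F1 | step 4 | N'-[4-(4-methoxybenzyl)-1-methyl-1H-imidazol-2-yl]-N,N-dimethylformimidamide | COc1ccc(Cc2cn(C)c(N=CN(C)C)n2)cc1
F2 | step 4 | N'-[5-iodo-4-(4-methoxybenzyl)-1-methyl-1H-imidazol-2-yl]-N,N-dimethylformimidamide | COc1ccc(Cc2nc(N=CN(C)C)n(C)c2I)cc1
F3 | step 4 | {2-[(dimethylaminomethylidene)amino]-4-(4-methoxybenzyl)-1-methyl-1H-imidazol-5-yl}magnesium chloride | COc1ccc(Cc2nc(N=CN(C)C)n(C)c2[Mg]Cl)cc1
F4 | step 4 | sodium 5-formyl-2,3-dimethoxyphenolate | COc1cc(C=O)cc([O-])c1OC.[Na+]
F5 | step 4 | N'-{5-[hydroxy(3-hydroxy-4,5-dimethoxyphenyl)methyl]-4-(4-methoxybenzyl)-1-methyl-1H-imidazol-2-yl}-N,N-dimethylformimidamide (racemic) | COc1ccc(Cc2nc(N=CN(C)C)n(C)c2C(O)c2cc(O)c(OC)c(OC)c2)cc1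
F6 | step 4 | N'-[5-(3-hydroxy-4,5-dimethoxybenzyl)-4-(4-methoxybenzyl)-1-methyl-1H-imidazol-2-yl]-N,N-dimethylformimidamide | COc1ccc(Cc2nc(N=CN(C)C)n(C)c2Cc2cc(O)c(OC)c(OC)c2)cc1
F7 | step 6 | ethyl 2-{[5-(3-hydroxy-4,5-dimethoxybenzyl)-4-(4-methoxybenzyl)-1-methyl-1H-imidazol-2-yl]amino}-2-iminoacetate | CCOC(=O)C(=N)Nc1nc(Cc2ccc(OC)cc2)c(Cc2cc(O)c(OC)c(OC)c2)n1C
F8 | step 6 | ethyl 2-{[5-(3-hydroxy-4,5-dimethoxybenzyl)-4-(4-methoxybenzyl)-1-methyl-1H-imidazol-2-yl]amino}-2-[(methylcarbamoyl)imino]acetate | CCOC(=O)C(=NC(=O)NC)Nc1nc(Cc2ccc(OC)cc2)c(Cc2cc(O)c(OC)c(OC)c2)n1C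
F9 | step 3 | tert-butyl [3-(4-methoxyphenyl)prop-2-yn-1-yl](methyl)carbamate | COc1ccc(C#CCN(C)C(=O)OC(C)(C)C)cc1
F10 | step 3 | (5Z)-5-(4-methoxybenzylidene)-3-methyl-1,3-oxazolidin-2-one | COc1ccc(/C=C2/CN(C)C(=O)O2)cc1
F11 | step 3 | 1-(4-methoxyphenyl)-3-(methylamino)propan-2-one hydrochloride | CNCC(=O)Cc1ccc(OC)cc1.Cl
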